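The readings were computed for an exercise, noise included.

| setting | maple | elm | north | south-east | west |
|---|---|---|---|---|---|
| substrate | 0.025 M | 0.038 M | 0.050 M | 0.050 M | 0.050 M |
| temperature | −2 °C | 14 °C | 5 °C | 20 °C | −10 °C |
| remark | run made earlier | run made earlier |  |  |  |
| time |  |  | 20 h | 20 h | 20 h |

| run | time / h | target / % | substrate / % |
|---|---|---|---|
| maple | 1.33 | 0 | 95.3 |
| maple | 2.50 | 0.5 | 89.4 |
| maple | 5.00 | 1.9 | 82.2 |
| maple | 8.00 | 6.2 | 72.9 |
| maple | 15.0 | 13.4 | 56.0 |
| elm | 2.00 | 17.3 | 53.1 |
| elm | 4.00 | 32.5 | 27.7 |
| elm | 6.00 | 39.8 | 14.5 |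
| elm | 8.00 | 42.2 | 8.3 |
| elm | 10.0 | 41.9 | 4.1 |

(each reading ± 0.5 percentage points)

- the flask that comes out highest in amount of target, in percent of the substrate charged, or "all alike" when all lie within 1.5 percentage points (north / south-east / west / all alike)
- target at the end, in percent of the substrate charged, north
- target at the end, in percent of the substrate charged, south-east
- target at the end, in percent of the substrate charged, west

Of the substrate charged, elm still holds 27.7% after 4.00 h and maple holds 56.0% after 15.0 h. I read that loss as first order, with k the rate constant of substrate, so the fraction left is exp(−kt). Maple gives k = 0.0387 /h and elm gives 0.321 /h, which means an activation energy of 85.6 kJ/mol and, at 5 °C, k = 0.101 /h.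

So the number of substrate lifetimes north runs, n = kt (the Damköhler number of a batch), is 2.01. Elm reaches n = 1.93 at 6.00 h with target 39.8%. North looks like elm run slowly: its k is smaller, its time is longer, and it ends at nearly the same n. I commit to about that target.

West has n = 0.244, which falls between maple's n of 0.193 at 5.00 h and 0.310 at 8.00 h, where target reads 1.9% and 6.2%, so I expect a few per cent. South-east has n = 13.4, well beyond elm's last reading at 3.21, so I give no figure for it.

The forecast names north as highest, with 45% there, 6% in south-east and 2.7% in west. Its ground for the low south-east figure is that there the target “forms quickly, then decays”.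

The flasks give 42.4% in north, 17.8% in south-east and 3.38% in west, so north is highest. South-east stands 12 percentage points above the forecast.

    substrate → intermediate (k = 0.661 /h, Ea = 85.0 kJ/mol)
    intermediate ⇌ target (K = 1.30, k = 1.60 /h, Ea = 96.0 kJ/mol, ΔH = −7.00 kJ/mol)
    intermediate ⇌ isomer of the product (K = 7.50, k = 0.224 /h, Ea = 102 kJ/mol, ΔH = −2.00 kJ/mol)
    (constants at 20 °C)

North's n predicts 13.4% of substrate, and north holds 13%. The neighbour, north stopped at 12 h, has n = 1.21, which predicts 29.9%; it holds 29.8% of substrate and 31.8% of target, beside elm's 32.5% at n = 1.28. South-east, with n = 13.4, has 0% of substrate left, and because target goes back to intermediate, it ends with 17.8% of target, where the same run without that back step gives 92.2%.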